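At early times two things happened in each flask: the solid substrate dissolved towards its solubility, and the second substrate took partner away, its step having a constant ten times that of the target's step.

| flask | solid substrate | partner | second substrate | temperature | time |
|---|---|---|---|---|---|
| Sunday's | 0.43 M | 0.430 M | 0.0860 M | 20 °C | 1.0 h |
| Monday's | 0.43 M | 0.430 M | 0.0860 M | 40 °C | 1.0 h |
| Friday's | 0.43 M | 0.430 M | 0.0860 M | 60 °C | 1.0 h |

    starting material + partner ⇌ target (K1 = 17.9 /M, k1 = 4.68 × 10⁻⁴ /M/s, Ea1 = 68.0 kJ/mol, ΔH1 = −45.0 kJ/mol)
    second substrate + partner → second product (k2 = 0.00456 /M/s, Ea2 = 71.0 kJ/mol)
    starting material + second substrate → cross product (k3 = 6.51 × 10⁻⁴ /M/s, Ea3 = 73.0 kJ/mol)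
    solid substrate ⇌ starting material, rate k4*(cs4 - [starting material]) while solid is left; crystals form when [starting material] > cs4 (cs4 = 0.25 M, k4 = 7.96 × 10⁻⁴ /s)
    (constants at 20 °C)

- solid substrate is a solid; its amount is given per volume of the solution
- the constants hold at 20 °C; other temperatures follow from the activation energies and enthalpies
- at the start none of the solid substrate is in solution
- what has only dissolved of solid substrate counts as not reacted

* the flask that comes out highest in amount of target, in percent of the solid substrate charged, or "all alike" when all lie within 1.5 percentage points (Sunday's / Monday's / Friday's / all alike)
* target at the end, in percent of the solid substrate charged, Sunday's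
* target at the end, in percent of the solid substrate charged, Monday's
* target at the end, in percent of the solid substrate charged, Friday's

I turned the question round and asked what a win for the hottest flask, Friday's, would need. Its target had to pass what Monday's made, so I froze two concentrations as an estimate. While solid lay in the flask I held c(starting material) at 0.25 M, and I took the partner available to the target's step as 0.344 M, the charge less the second substrate. Equilibrium then reads c(target) = K × 0.25 M × (0.344 M − c(target)). With Friday's constant of 1.95 /M this gave 26.2% of the charge. I called this the saturation ceiling: the target that stands at equilibrium over a saturated solution. The picture held for Friday's, since target and dissolved material together came to 84.4% of the charge, which left solid over.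

For Monday's I took the constant roughly as the geometric mean of Sunday's and Friday's, 5.91 /M. Its ceiling came to 47.7%, higher than Friday's, though rough: with the dissolved material at its solubility the total would be 106% of the charge, more than was charged, so the solid would be gone first and the figure stood too high. The forward step alone, taken at the frozen concentrations from the start and with its constant raised roughly by the square root of 28, reckoned to a pace of 180% of the charge per hour, a pace and not an amount, far above that ceiling. The same reckoning for Sunday's gave 33.7%, below Monday's ceiling. A win for Friday's therefore needed Monday's to stop near half of its ceiling, and I committed to Monday's.

The forecast also named Monday's, with 16.8% for Sunday's, 36% for Monday's and 23.7% for Friday's, holding that Friday's is “capped by an equilibrium that has dropped sharply with heat and by dissolution”. Its Sunday's figure lay well below my 33.7%.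

The flasks gave 17.7% on Sunday's, 36.2% on Monday's and 23.5% on Friday's, so Monday's came out highest. Left for 10.0 h, Friday's flask stood at 26.2% with 15.6% of the solid still present, against its ceiling of 26.2%. A neighbour of Monday's flask, charged with 1.7 M of solid substrate, has the same ceiling in molar terms, which is 12.1% of its larger charge. After 1.00 h, with 79.5% of its solid left, that neighbour held 9.16% as target.

(The rate constants were set for the occasion; no experiment stands behind them.)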